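**Plan**

1. Numbering follows the furo[3,2-c]pyran-4-one core: O1, C2 (aryl), C3 (ring B), C3a, C4 (lactone C=O), C7a; ring A is the fused 2-pyranone, ring B the pendant 4-hydroxy-2-pyranone (O1'–C6'). Retrosynthetically the four phenol protecting groups go first, then ring B is cut at O1'–C2' and C5'–C6', which leaves a formyl group on C3.
2. The dihydrofuran is cut at O1–C2 and re-tied as C3a–C2, giving a spirocyclopropane on C3a of a pyran-2,4-dione. Its C3a–C2 and C3a–C3 bonds are then cut to a 3-bromo-4-hydroxy-2-pyranone (ring A) and an E-cinnamaldehyde.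
3. Enabling feature: C2 is benzylic to a para-oxygenated aryl group (donor) and lies one atom from C3a, the carbon between the C4 lactone carbonyl and the C7a carbonyl of ring A (double acceptor). This is the pattern of a donor–acceptor cyclopropane spiro-fused at C3a, which can open at C3a–C2 and re-close through the oxygen on C7a.
4. Forward order: ring A (acylketene cyclisation), cyclopropane, dihydrofuran (ring expansion), ring B (second acylketene cyclisation), desilylation. The two aryl-C3 units come from caffeic acid and 3,4-dihydroxybenzaldehyde, the acetate units of both pyranones from one dioxinone.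
5. Stereochemistry: an (S)-diarylprolinol silyl ether fixes the benzylic carbon in the Michael step and the E-enal places formyl trans to aryl, which sets C3. C3 is not touched again and directs C2 trans when O1–C2 forms.

Key step: step 8

Remarks: Ar = 3,4-bis(tert-butyldimethylsilyloxy)phenyl (TBS = tert-butyldimethylsilyl). The phenols are carried as TBS ethers so that the last step needs only fluoride and no Lewis acid acts on the benzylic O1–C2 bond.
Assumption: the target is the trans-(2S,3S) isomer encoded by the given SMILES. The spiro carbon of 14 is a stereocentre that disappears in step 8, so either epimer (or a mixture) is carried forward.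

**Route**

Step 1
Reactants: 1 caffeic acid, (E)-3-(3,4-dihydroxyphenyl)prop-2-enoic acid
Product: 3 (E)-3-Ar-prop-2-enoic acid, via silyl ester 2 (not isolated)
Conditions: TBSCl (3.3 equiv), imidazole, DMF, rt; then AcOH, THF–H2O, rt
Reagents that add atoms: tert-butyldimethylsilyl chloride, CC(C)(C)[Si](C)(C)Cl
Why: Imidazole-mediated silylation covers both phenols and the acid, and only the far more labile silyl ester is hydrolysed by aqueous acetic acid (standard protection of a hydroxycinnamic acid).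

Step 2
Reactants: 3 (E)-3-Ar-prop-2-enoic acid; 4 2,2,6-trimethyl-4H-1,3-dioxin-4-one
Product: 7 6-[(E)-4-Ar-2-oxobut-3-en-1-yl]-2,2-dimethyl-4H-1,3-dioxin-4-one, via acyl imidazolide 5 (not isolated), via lithium dienolate 6 (not isolated)
Conditions: 3, 1,1'-carbonyldiimidazole, THF, rt; separately 4, LiN(SiMe3)2, THF, −78 °C; 5 added to 6 (2.2 equiv), −78 → −40 °C; aq. NH4Cl
Reagents that add atoms: none
Why: Claisen-type C-acylation of the γ-lithiated dioxinone by an acyl imidazolide is a known way to 6-(2-oxoalkyl)dioxinones; the second equivalent of dienolate absorbs the acidity of the β-dicarbonyl product, and the hard enolate adds 1,2 rather than 1,4 to the cinnamoyl unit.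

Step 3
Reactants: 7 6-[(E)-4-Ar-2-oxobut-3-en-1-yl]-2,2-dimethyl-4H-1,3-dioxin-4-one
Product: 9 4-hydroxy-6-[(E)-2-Ar-ethenyl]-2H-pyran-2-one (ring A), via acylketene 8 (not isolated)
Conditions: toluene, 110 °C
Reagents that add atoms: none
Why: Thermal retro-hetero-Diels–Alder loss of acetone gives an acylketene whose ketone enol oxygen closes onto the ketene carbon (6π-oxa-electrocyclisation), the standard dioxinone route to 6-substituted 4-hydroxy-2-pyranones.

Step 4
Reactants: 9 4-hydroxy-6-[(E)-2-Ar-ethenyl]-2H-pyran-2-one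
Product: 10 3-bromo-4-hydroxy-6-[(E)-2-Ar-ethenyl]-2H-pyran-2-one
Conditions: NBS (1.0 equiv), CH2Cl2, 0 °C, dark
Reagents that add atoms: N-bromosuccinimide, O=C1CCC(=O)N1Br
Why: Electrophilic α-halogenation of a cyclic 1,3-dicarbonyl enol, in which C3 of the 4-hydroxy-2-pyranone is far more nucleophilic than the acceptor-conjugated styrene or the silylated arenes, as in the known bromination of 4-hydroxy-6-methyl-2-pyranone.

Step 5
Reactants: 11 3,4-dihydroxybenzaldehyde
Product: 12 3,4-bis(tert-butyldimethylsilyloxy)benzaldehyde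
Conditions: TBSCl (2.4 equiv), imidazole, DMF, rt
Reagents that add atoms: tert-butyldimethylsilyl chloride, CC(C)(C)[Si](C)(C)Cl
Why: Standard imidazole-mediated silylation of phenols, which leaves the aldehyde untouched.

Step 6
Reactants: 12 3,4-bis(tert-butyldimethylsilyloxy)benzaldehyde
Product: 13 (E)-3-Ar-prop-2-enal
Conditions: Ph3P=CHCHO (1.2 equiv), toluene, 80 °C
Reagents that add atoms: (triphenylphosphoranylidene)acetaldehyde, O=CC=P(c1ccccc1)(c1ccccc1)c1ccccc1
Why: Wittig olefination with the stabilised formyl ylide should give the E-enal, the ylide being kept near one equivalent to limit a second homologation.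

Step 7
Reactants: 10 3-bromo-4-hydroxy-6-[(E)-2-Ar-ethenyl]-2H-pyran-2-one; 13 (E)-3-Ar-prop-2-enal
Product: 14 (1R,2S)-2-Ar-6-[(E)-2-Ar-ethenyl]-4,8-dioxo-5-oxaspiro[2.5]oct-6-ene-1-carbaldehyde (aryl and formyl trans; spiro carbon C3 of either configuration)
Conditions: (S)-2-[diphenyl(trimethylsilyloxy)methyl]pyrrolidine (20 mol%), 2,6-lutidine (1.1 equiv), CH2Cl2, 0 °C; short silica plug, used at once
Reagents that add atoms: none
Why: Organocatalytic Michael-initiated ring closure as known for α-bromo-1,3-dicarbonyl compounds and enals: the enolate of 10 adds through C3 to the Si face of the E-iminium β-carbon (the Re face is screened by the diphenyl(silyloxy)methyl group of the (S)-catalyst), and the resulting enamine displaces bromide from the now quaternary carbon in a 3-exo-tet closure that places formyl trans to aryl, so the catalyst fixes the aryl-bearing carbon as S and through it the formyl-bearing carbon as R.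

Step 8
Reactants: 14 (1R,2S)-2-Ar-6-[(E)-2-Ar-ethenyl]-4,8-dioxo-5-oxaspiro[2.5]oct-6-ene-1-carbaldehyde
Product: 15 (2S,3S)-2-Ar-6-[(E)-2-Ar-ethenyl]-4-oxo-2,3-dihydro-4H-furo[3,2-c]pyran-3-carbaldehyde
Conditions: MgI2 (30 mol%), THF, 0 °C → rt, no base
Reagents that add atoms: none
Why: MgI2 chelates the two carbonyl groups on the spiro carbon and iodide opens the polarised C3a–C2 bond at the benzylic carbon with inversion, after which the magnesium enolate of ring A displaces iodide through its C7a oxygen with a second inversion and so forms O1–C2 (an aryl-stabilised benzylic cation paired with the enolate is the limiting alternative and closes the same way). This is a Cloke–Wilson rearrangement of a donor-substituted spirocyclopropyl 1,3-dicarbonyl compound, the closest known case being the iodide- or acid-promoted expansion of 1-arylspiro[2.5]octane-4,8-diones to 2-aryl-tetrahydrobenzofuran-4-ones. The dihydrofuran ring (O1, C2, C3, C3a, C7a) closes by a 5-exo-tet O-alkylation. C2 is the only stereocentre made: double inversion returns oxygen to the face that the C3a–C2 bond occupied, which is trans to the formyl group, and an ionised pathway should give the same (2S) centre because the untouched (3S) centre from step 7 makes the trans ring the favoured one. Three selectivities are needed: cleavage of C3a–C2 and not C3a–C3 (only C2 carries the 4-silyloxyaryl donor and only this cleavage leaves a 1,3-dicarbonyl enolate), closure through the ketone oxygen and not the lactone carbonyl oxygen (it leads to the aromatic 2-pyranone, and the Lewis acid can reopen the ring so the more stable fused isomer should accumulate), and survival of the C3–H next to the formyl group (no base is present).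

Step 9
Reactants: 4 2,2,6-trimethyl-4H-1,3-dioxin-4-one
Product: 16 trimethyl[(2,2-dimethyl-6-methylidene-6H-1,3-dioxin-4-yl)oxy]silane
Conditions: LiN(iPr)2, THF, −78 °C; TMSCl
Reagents that add atoms: chlorotrimethylsilane, C[Si](C)(C)Cl
Why: Kinetic deprotonation at the 6-methyl group and O-silylation of the dienolate give the known silyl dienol ether used in vinylogous Mukaiyama aldol reactions.

Step 10
Reactants: 15 (2S,3S)-2-Ar-6-[(E)-2-Ar-ethenyl]-4-oxo-2,3-dihydro-4H-furo[3,2-c]pyran-3-carbaldehyde; 16 trimethyl[(2,2-dimethyl-6-methylidene-6H-1,3-dioxin-4-yl)oxy]silane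
Product: 17 6-{2-hydroxy-2-[(2S,3R)-2-Ar-6-[(E)-2-Ar-ethenyl]-4-oxo-2,3-dihydro-4H-furo[3,2-c]pyran-3-yl]ethyl}-2,2-dimethyl-4H-1,3-dioxin-4-one (both carbinol epimers; C3 unchanged in space, its descriptor changes by priority only)
Conditions: BF3·OEt2 (1.2 equiv), CH2Cl2, −78 °C; aq. NaHCO3
Reagents that add atoms: none
Why: Vinylogous Mukaiyama aldol reaction in which the BF3-activated aldehyde is attacked by the γ-carbon of the silyl dienol ether at −78 °C without any base, so the C3–H next to the carbonyl is not removed, and the new carbinol centre forms unselectively but is erased in step 11.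

Step 11
Reactants: 17 6-{2-hydroxy-2-[(2S,3R)-2-Ar-6-[(E)-2-Ar-ethenyl]-4-oxo-2,3-dihydro-4H-furo[3,2-c]pyran-3-yl]ethyl}-2,2-dimethyl-4H-1,3-dioxin-4-one
Product: 18 6-{2-oxo-2-[(2S,3S)-2-Ar-6-[(E)-2-Ar-ethenyl]-4-oxo-2,3-dihydro-4H-furo[3,2-c]pyran-3-yl]ethyl}-2,2-dimethyl-4H-1,3-dioxin-4-one
Conditions: Dess–Martin periodinane (1.3 equiv), NaHCO3, CH2Cl2, 0 °C → rt
Reagents that add atoms: none
Why: Dess–Martin oxidation of the secondary alcohol under buffered, non-enolising conditions gives the β-keto dioxinone without touching C3, the arenes or the styrene.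

Step 12
Reactants: 18 6-{2-oxo-2-[(2S,3S)-2-Ar-6-[(E)-2-Ar-ethenyl]-4-oxo-2,3-dihydro-4H-furo[3,2-c]pyran-3-yl]ethyl}-2,2-dimethyl-4H-1,3-dioxin-4-one
Product: 20 (2S,3S)-2-Ar-6-[(E)-2-Ar-ethenyl]-3-(4-hydroxy-2-oxo-2H-pyran-6-yl)-2,3-dihydro-4H-furo[3,2-c]pyran-4-one (tetra-TBS hypholomine B), via acylketene 19 (not isolated)
Conditions: toluene, 110 °C, short heating
Reagents that add atoms: none
Why: The same acetone extrusion and 6π-oxa-electrocyclisation as in step 3 closes ring B under neutral conditions, and once ring B is aromatic the C3–H is no longer activated by a carbonyl group.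

Step 13
Reactants: 20 (2S,3S)-2-Ar-6-[(E)-2-Ar-ethenyl]-3-(4-hydroxy-2-oxo-2H-pyran-6-yl)-2,3-dihydro-4H-furo[3,2-c]pyran-4-one
Product: 21 hypholomine B, (2S,3S)-2-(3,4-dihydroxyphenyl)-6-[(E)-2-(3,4-dihydroxyphenyl)ethenyl]-3-(4-hydroxy-2-oxo-2H-pyran-6-yl)-2,3-dihydro-4H-furo[3,2-c]pyran-4-one
Conditions: KHF2 (excess), MeOH–THF, rt, under argon
Reagents that add atoms: none
Why: Fluoride cleaves the four aryl silyl ethers (KHF2 in methanol is selective for phenolic silyl ethers) at near-neutral pH, which avoids Lewis-acid ionisation of the benzylic O1–C2 bond and base-promoted oxidation of the catechols.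

**Compound list**

1 | caffeic acid, (E)-3-(3,4-dihydroxyphenyl)prop-2-enoic acid | O=C(O)/C=C/c1ccc(O)c(O)c1 | starting material
2 | tert-butyldimethylsilyl (E)-3-Ar-prop-2-enoate | CC(C)(C)[Si](C)(C)OC(=O)/C=C/c1ccc(O[Si](C)(C)C(C)(C)C)c(O[Si](C)(C)C(C)(C)C)c1 | intermediate
3 | (E)-3-Ar-prop-2-enoic acid | O=C(O)/C=C/c1ccc(O[Si](C)(C)C(C)(C)C)c(O[Si](C)(C)C(C)(C)C)c1 | intermediate
4 | 2,2,6-trimethyl-4H-1,3-dioxin-4-one | CC1=CC(=O)OC(C)(C)O1 | starting material
5 | (E)-3-Ar-1-(1H-imidazol-1-yl)prop-2-en-1-one | O=C(/C=C/c1ccc(O[Si](C)(C)C(C)(C)C)c(O[Si](C)(C)C(C)(C)C)c1)n1ccnc1 | intermediate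
6 | lithium 2,2-dimethyl-6-methylidene-6H-1,3-dioxin-4-olate | [Li+].C=C1C=C([O-])OC(C)(C)O1 | intermediate
7 | 6-[(E)-4-Ar-2-oxobut-3-en-1-yl]-2,2-dimethyl-4H-1,3-dioxin-4-one | CC1(C)OC(CC(=O)/C=C/c2ccc(O[Si](C)(C)C(C)(C)C)c(O[Si](C)(C)C(C)(C)C)c2)=CC(=O)O1 | intermediate
8 | (E)-7-Ar-3,5-dioxohepta-1,6-dien-1-one (acylketene) | O=C=CC(=O)CC(=O)/C=C/c1ccc(O[Si](C)(C)C(C)(C)C)c(O[Si](C)(C)C(C)(C)C)c1 | intermediate
9 | 4-hydroxy-6-[(E)-2-Ar-ethenyl]-2H-pyran-2-one | O=c1cc(O)cc(/C=C/c2ccc(O[Si](C)(C)C(C)(C)C)c(O[Si](C)(C)C(C)(C)C)c2)o1 | intermediate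
10 | 3-bromo-4-hydroxy-6-[(E)-2-Ar-ethenyl]-2H-pyran-2-one | O=c1oc(/C=C/c2ccc(O[Si](C)(C)C(C)(C)C)c(O[Si](C)(C)C(C)(C)C)c2)cc(O)c1Br | intermediate
11 | 3,4-dihydroxybenzaldehyde | O=Cc1ccc(O)c(O)c1 | starting material
12 | 3,4-bis(tert-butyldimethylsilyloxy)benzaldehyde | O=Cc1ccc(O[Si](C)(C)C(C)(C)C)c(O[Si](C)(C)C(C)(C)C)c1 | intermediate
13 | (E)-3-Ar-prop-2-enal | O=C/C=C/c1ccc(O[Si](C)(C)C(C)(C)C)c(O[Si](C)(C)C(C)(C)C)c1 | intermediate
14 | (1R,2S)-2-Ar-6-[(E)-2-Ar-ethenyl]-4,8-dioxo-5-oxaspiro[2.5]oct-6-ene-1-carbaldehyde (spiro carbon undefined) | O=C[C@@H]1[C@@H](c2ccc(O[Si](C)(C)C(C)(C)C)c(O[Si](C)(C)C(C)(C)C)c2)C13C(=O)C=C(/C=C/c2ccc(O[Si](C)(C)C(C)(C)C)c(O[Si](C)(C)C(C)(C)C)c2)OC3=O | intermediate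
15 | (2S,3S)-2-Ar-6-[(E)-2-Ar-ethenyl]-4-oxo-2,3-dihydro-4H-furo[3,2-c]pyran-3-carbaldehyde | O=C[C@H]1c2c(cc(/C=C/c3ccc(O[Si](C)(C)C(C)(C)C)c(O[Si](C)(C)C(C)(C)C)c3)oc2=O)O[C@@H]1c1ccc(O[Si](C)(C)C(C)(C)C)c(O[Si](C)(C)C(C)(C)C)c1 | intermediate
16 | trimethyl[(2,2-dimethyl-6-methylidene-6H-1,3-dioxin-4-yl)oxy]silane | C=C1C=C(O[Si](C)(C)C)OC(C)(C)O1 | intermediate
17 | 6-{2-hydroxy-2-[(2S,3R)-2-Ar-6-[(E)-2-Ar-ethenyl]-4-oxo-2,3-dihydro-4H-furo[3,2-c]pyran-3-yl]ethyl}-2,2-dimethyl-4H-1,3-dioxin-4-one (carbinol carbon undefined) | CC1(C)OC(CC(O)[C@H]2c3c(cc(/C=C/c4ccc(O[Si](C)(C)C(C)(C)C)c(O[Si](C)(C)C(C)(C)C)c4)oc3=O)O[C@@H]2c2ccc(O[Si](C)(C)C(C)(C)C)c(O[Si](C)(C)C(C)(C)C)c2)=CC(=O)O1 | intermediate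
18 | 6-{2-oxo-2-[(2S,3S)-2-Ar-6-[(E)-2-Ar-ethenyl]-4-oxo-2,3-dihydro-4H-furo[3,2-c]pyran-3-yl]ethyl}-2,2-dimethyl-4H-1,3-dioxin-4-one | CC1(C)OC(CC(=O)[C@H]2c3c(cc(/C=C/c4ccc(O[Si](C)(C)C(C)(C)C)c(O[Si](C)(C)C(C)(C)C)c4)oc3=O)O[C@@H]2c2ccc(O[Si](C)(C)C(C)(C)C)c(O[Si](C)(C)C(C)(C)C)c2)=CC(=O)O1 | intermediate
19 | 5-[(2S,3S)-2-Ar-6-[(E)-2-Ar-ethenyl]-4-oxo-2,3-dihydro-4H-furo[3,2-c]pyran-3-yl]-3,5-dioxopent-1-en-1-one (acylketene) | O=C=CC(=O)CC(=O)[C@H]1c2c(cc(/C=C/c3ccc(O[Si](C)(C)C(C)(C)C)c(O[Si](C)(C)C(C)(C)C)c3)oc2=O)O[C@@H]1c1ccc(O[Si](C)(C)C(C)(C)C)c(O[Si](C)(C)C(C)(C)C)c1 | intermediate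
20 | (2S,3S)-2-Ar-6-[(E)-2-Ar-ethenyl]-3-(4-hydroxy-2-oxo-2H-pyran-6-yl)-2,3-dihydro-4H-furo[3,2-c]pyran-4-one | O=c1cc(O)cc([C@H]2c3c(cc(/C=C/c4ccc(O[Si](C)(C)C(C)(C)C)c(O[Si](C)(C)C(C)(C)C)c4)oc3=O)O[C@@H]2c2ccc(O[Si](C)(C)C(C)(C)C)c(O[Si](C)(C)C(C)(C)C)c2)o1 | intermediate
21 | hypholomine B, (2S,3S)-2-(3,4-dihydroxyphenyl)-6-[(E)-2-(3,4-dihydroxyphenyl)ethenyl]-3-(4-hydroxy-2-oxo-2H-pyran-6-yl)-2,3-dihydro-4H-furo[3,2-c]pyran-4-one | O=c1cc(O)cc([C@H]2c3c(cc(/C=C/c4ccc(O)c(O)c4)oc3=O)O[C@@H]2c2ccc(O)c(O)c2)o1 | target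

**Step count and risks**

Total: 13 steps. Longest linear sequence: 10 steps (1, 2, 3, 4, 7, 8, 10, 11, 12, 13 from caffeic acid). Steps 5 and 6 (enal) and step 9 (silyl dienol ether) are side branches.

Step 7 (cyclopropanation). The cascade may derail in three ways. Bromine may be transferred from the quaternary C–Br carbon to the enamine, after which the ring A enolate would close through oxygen and put aryl on C3 and formyl on C2 of a dihydrofuran. Amine or base may open the formylcyclopropane by β-elimination. The hindered, weakly nucleophilic bromo enolate may add sluggishly, with loss of facial control. The fallback sets out from 9 and 13 and comes back at 14; it brings the halogen in only after the C–C bond has been made. Iminium-catalysed Michael addition of unhalogenated 9 to 13 with the same (S)-catalyst, a known reaction of 4-hydroxy-2-pyranones and 4-hydroxycoumarins with enals, should give the lactol (4S)-4-Ar-2-hydroxy-7-[(E)-2-Ar-ethenyl]-3,4-dihydro-2H,5H-pyrano[4,3-b]pyran-5-one F1. N-Chlorosuccinimide in CH2Cl2 should chlorinate C3 of its ring-opened hydroxypyranone tautomer to the chloro dione aldehyde 3-chloro-3-[(1S)-1-Ar-3-oxopropyl]-6-[(E)-2-Ar-ethenyl]-2H-pyran-2,4(3H)-dione F2. A catalytic secondary amine (pyrrolidine–AcOH, with 2,6-lutidine as acid scavenger) then closes the cyclopropane by enamine C-alkylation (3-exo-tet), chloride being a much poorer halogen donor than bromide, and 14 is reached.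

Step 8 (ring expansion). The closure may run through the lactone carbonyl oxygen instead of the ketone oxygen, or the Lewis acid may enolise the formyl group so that the ring A oxygen is expelled from C2 and the C3 centre is lost; 15 may also degrade on isolation. The fallback sets out from 14 and comes back at 17; it changes the oxidation level of the C3 substituent before the ring is expanded. A TMSOTf-catalysed vinylogous Mukaiyama aldol reaction of 14 with 16 (CH2Cl2, −78 °C), which hands the silyl group to the new oxygen, should give the silyl-protected aldol adduct 6-{2-[(1R,2S)-2-Ar-6-[(E)-2-Ar-ethenyl]-4,8-dioxo-5-oxaspiro[2.5]oct-6-en-1-yl]-2-(trimethylsilyloxy)ethyl}-2,2-dimethyl-4H-1,3-dioxin-4-one F3 with the cyclopropane intact; the silyl ether keeps the alcohol from attacking the neighbouring lactone. MgI2 then brings about the same C3a–C2 cleavage and O1–C2 closure on a substrate without an enolisable formyl group and gives the dihydrofuran silyl ether 6-{2-[(2S,3S)-2-Ar-6-[(E)-2-Ar-ethenyl]-4-oxo-2,3-dihydro-4H-furo[3,2-c]pyran-3-yl]-2-(trimethylsilyloxy)ethyl}-2,2-dimethyl-4H-1,3-dioxin-4-one F4. Citric acid in methanol frees the alcohol, which is 17.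

Step 12 (thermal closure of ring B). At 110 °C the C3–H of 18, flanked by the ketone and β to the ring A oxygen, may be lost by β-elimination (retro-oxa-Michael opening of the dihydrofuran) before the acylketene has closed, which would erode C2 and C3. The fallback sets out from 15 and comes back at 20; it closes ring B at or below room temperature by lactonisation of an open-chain ester. BF3·OEt2-mediated aldol reaction of 15 with 1-tert-butoxy-1,3-bis(trimethylsilyloxy)buta-1,3-diene should give the δ-hydroxy-β-keto ester tert-butyl 5-hydroxy-3-oxo-5-[(2S,3R)-2-Ar-6-[(E)-2-Ar-ethenyl]-4-oxo-2,3-dihydro-4H-furo[3,2-c]pyran-3-yl]pentanoate F5. Dess–Martin oxidation gives the β,δ-diketo ester tert-butyl 3,5-dioxo-5-[(2S,3S)-2-Ar-6-[(E)-2-Ar-ethenyl]-4-oxo-2,3-dihydro-4H-furo[3,2-c]pyran-3-yl]pentanoate F6. Trifluoroacetic acid followed by trifluoroacetic anhydride (CH2Cl2, 0 °C) cleaves the tert-butyl ester and cyclodehydrates the diketo acid, a known route from 3,5-dioxo esters to 4-hydroxy-2-pyranones, and 20 is reached.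

**Further compounds**

F1 | step 7 | (4S)-4-Ar-2-hydroxy-7-[(E)-2-Ar-ethenyl]-3,4-dihydro-2H,5H-pyrano[4,3-b]pyran-5-one | OC1C[C@@H](c2ccc(O[Si](C)(C)C(C)(C)C)c(O[Si](C)(C)C(C)(C)C)c2)c2c(cc(/C=C/c3ccc(O[Si](C)(C)C(C)(C)C)c(O[Si](C)(C)C(C)(C)C)c3)oc2=O)O1
F2 | step 7 | 3-chloro-3-[(1S)-1-Ar-3-oxopropyl]-6-[(E)-2-Ar-ethenyl]-2H-pyran-2,4(3H)-dione | O=CC[C@@H](c1ccc(O[Si](C)(C)C(C)(C)C)c(O[Si](C)(C)C(C)(C)C)c1)C1(Cl)C(=O)C=C(/C=C/c2ccc(O[Si](C)(C)C(C)(C)C)c(O[Si](C)(C)C(C)(C)C)c2)OC1=O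
F3 | step 8 | 6-{2-[(1R,2S)-2-Ar-6-[(E)-2-Ar-ethenyl]-4,8-dioxo-5-oxaspiro[2.5]oct-6-en-1-yl]-2-(trimethylsilyloxy)ethyl}-2,2-dimethyl-4H-1,3-dioxin-4-one | C[Si](C)(C)OC(CC1=CC(=O)OC(C)(C)O1)[C@@H]1[C@@H](c2ccc(O[Si](C)(C)C(C)(C)C)c(O[Si](C)(C)C(C)(C)C)c2)C12C(=O)C=C(/C=C/c3ccc(O[Si](C)(C)C(C)(C)C)c(O[Si](C)(C)C(C)(C)C)c3)OC2=O
F4 | step 8 | 6-{2-[(2S,3S)-2-Ar-6-[(E)-2-Ar-ethenyl]-4-oxo-2,3-dihydro-4H-furo[3,2-c]pyran-3-yl]-2-(trimethylsilyloxy)ethyl}-2,2-dimethyl-4H-1,3-dioxin-4-one | C[Si](C)(C)OC(CC1=CC(=O)OC(C)(C)O1)[C@H]1c2c(cc(/C=C/c3ccc(O[Si](C)(C)C(C)(C)C)c(O[Si](C)(C)C(C)(C)C)c3)oc2=O)O[C@@H]1c1ccc(O[Si](C)(C)C(C)(C)C)c(O[Si](C)(C)C(C)(C)C)c1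
F5 | step 12 | tert-butyl 5-hydroxy-3-oxo-5-[(2S,3R)-2-Ar-6-[(E)-2-Ar-ethenyl]-4-oxo-2,3-dihydro-4H-furo[3,2-c]pyran-3-yl]pentanoate | CC(C)(C)OC(=O)CC(=O)CC(O)[C@H]1c2c(cc(/C=C/c3ccc(O[Si](C)(C)C(C)(C)C)c(O[Si](C)(C)C(C)(C)C)c3)oc2=O)O[C@@H]1c1ccc(O[Si](C)(C)C(C)(C)C)c(O[Si](C)(C)C(C)(C)C)c1
F6 | step 12 | tert-butyl 3,5-dioxo-5-[(2S,3S)-2-Ar-6-[(E)-2-Ar-ethenyl]-4-oxo-2,3-dihydro-4H-furo[3,2-c]pyran-3-yl]pentanoate | CC(C)(C)OC(=O)CC(=O)CC(=O)[C@H]1c2c(cc(/C=C/c3ccc(O[Si](C)(C)C(C)(C)C)c(O[Si](C)(C)C(C)(C)C)c3)oc2=O)O[C@@H]1c1ccc(O[Si](C)(C)C(C)(C)C)c(O[Si](C)(C)C(C)(C)C)c1
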